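**Plan**

- Feature: ring A is numbered from the methoxy carbon (position 1) through the carbon bearing the oxygen to ring B (position 2) to the carbon bearing the ethano bridge to ring D (position 3), and positions 4 to 6 are CH. This is the pattern of a salicylate assembled from a γ-aryloxy β-keto ester (positions 6, 1 and 2) and a terminal alkynone (positions 5, 4 and 3), with a CO2Me group at position 6 as a removable activator.
- Retrosynthetic cuts, in order: the O–benzyl bond on ring C; the diaryl ether C–O bond between the ring D oxygen and ring C (opens the 18-membered ring); the bond from ring A position 6 to CO2Me; ring A between positions 5 and 6 and between positions 2 and 3; the O–CH2 bond of the keto ester; the ring B/ring C ethano bridge (as a stilbene).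
- Forward: rings B and C are joined by Wittig olefination and diimide reduction, and the ring B phenol is alkylated to keto ester 9. Ring D is carried in alkynone 14. Ring A is then built by benzannulation, which unites the two halves.
- End game: O-methylation, ester removal, MOM removal, Ullmann closure of the macrocycle, debenzylation.
- Stereochemistry: the target has no stereocentre; the alkene geometry of stilbene 6 is erased by reduction.

Key step: step 9

Assumption: the target is treated as a single, conformationally mobile macrocycle with no element of chirality to control, and stilbene 6 is used as its E/Z mixture.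

**Route**

Step 1
Reactants: 1 3-hydroxybenzyl alcohol
Product: 2 (3-hydroxybenzyl)triphenylphosphonium bromide
Conditions: PPh3·HBr, MeCN, reflux
Reagents that add atoms: triphenylphosphine hydrobromide, Br.c1ccc(cc1)P(c1ccccc1)c1ccccc1
Why: Direct conversion of a benzylic alcohol into its benzylphosphonium salt (protonation, loss of water, capture of the benzylic electrophile by the phosphine) should proceed cleanly because the phenol does not react with the phosphine.

Step 2
Reactants: 3 3-bromo-4-hydroxybenzaldehyde
Product: 4 4-(benzyloxy)-3-bromobenzaldehyde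
Conditions: BnBr, K2CO3, DMF, rt to 50 °C
Reagents that add atoms: benzyl bromide, BrCc1ccccc1
Why: Williamson etherification of the acidic ortho-bromophenol with a reactive benzylic bromide should be straightforward, and the aldehyde is inert to K2CO3.

Step 3
Reactants: 2 (3-hydroxybenzyl)triphenylphosphonium bromide; 4 4-(benzyloxy)-3-bromobenzaldehyde
Product: 6 3-[2-(4-benzyloxy-3-bromophenyl)ethenyl]phenol (E/Z mixture), via phosphonium ylide 5 (not isolated)
Conditions: KOtBu (2.2 equiv), THF, 0 °C to rt; then dilute HCl
Reagents that add atoms: none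
Why: Wittig olefination with two equivalents of base should work because the meta phenoxide of ylide 5 is not conjugated with the ylide carbon and so does not impair its addition to aldehyde 4; the alkene geometry is irrelevant since step 4 saturates it.

Step 4
Reactants: 6 3-[2-(4-benzyloxy-3-bromophenyl)ethenyl]phenol (E/Z mixture)
Product: 7 3-[2-(4-benzyloxy-3-bromophenyl)ethyl]phenol
Conditions: TsNHNH2, NaOAc, DME/H2O, reflux
Reagents that add atoms: none
Why: Diimide reduction transfers two hydrogens concertedly to the nonpolar C=C bond and should leave the aryl bromide and the benzyl ether untouched, which hydrogenation over palladium would not.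

Step 5
Reactants: 7 3-[2-(4-benzyloxy-3-bromophenyl)ethyl]phenol; 8 methyl 4-chloroacetoacetate
Product: 9 methyl 4-{3-[2-(4-benzyloxy-3-bromophenyl)ethyl]phenoxy}-3-oxobutanoate
Conditions: NaH (2.2 equiv), THF/DMF, 0 °C to rt; then dilute HCl
Reagents that add atoms: none
Why: Williamson-type SN2 displacement should succeed because the second equivalent of NaH stores the keto ester as its enolate while the unhindered phenoxide displaces the primary chloride, so the hindered ether bond to ring A position 2 is made while that carbon is still sp3.

Step 6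
Reactants: 10 methyl 3-(4-hydroxyphenyl)propanoate
Product: 11 methyl 3-[4-(methoxymethoxy)phenyl]propanoate
Conditions: MOMCl, i-Pr2NEt, CH2Cl2, 0 °C to rt
Reagents that add atoms: chloromethyl methyl ether, COCCl
Why: Acetal protection of the phenol gives a group that should survive Grignard reagents, Cs2CO3, hydroxide and the silver-catalysed step, and that acid removes later without touching the benzyl ether.

Step 7
Reactants: 11 methyl 3-[4-(methoxymethoxy)phenyl]propanoate
Product: 12 N-methoxy-N-methyl-3-[4-(methoxymethoxy)phenyl]propanamide
Conditions: MeNHOMe·HCl, i-PrMgCl (3 equiv), THF, −20 to 0 °C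
Reagents that add atoms: N,O-dimethylhydroxylamine hydrochloride, CNOC.Cl
Why: Weinreb amide formation by direct aminolysis of the methyl ester with the chloromagnesium amide should outpace enolisation and addition of i-PrMgCl to the ester at low temperature.

Step 8
Reactants: 12 N-methoxy-N-methyl-3-[4-(methoxymethoxy)phenyl]propanamide
Product: 14 5-[4-(methoxymethoxy)phenyl]pent-1-yn-3-one, via magnesium chelate 13 (not isolated)
Conditions: HC≡CMgBr (0.5 M in THF, 2 equiv), THF, 0 °C; inverse quench into cold aq. NaHSO4
Reagents that add atoms: ethynylmagnesium bromide, C#C[Mg]Br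
Why: In this Weinreb ketone synthesis the five-membered chelate 13 holds the tetrahedral adduct until work-up so only one ethynyl group adds, and the cold acidic quench protonates the released amine before it can add to the ynone.

Step 9
Reactants: 9 methyl 4-{3-[2-(4-benzyloxy-3-bromophenyl)ethyl]phenoxy}-3-oxobutanoate; 14 5-[4-(methoxymethoxy)phenyl]pent-1-yn-3-one
Product: 17 methyl 3-{3-[2-(4-benzyloxy-3-bromophenyl)ethyl]phenoxy}-2-hydroxy-4-{2-[4-(methoxymethoxy)phenyl]ethyl}benzoate, via Michael adduct 15 (not isolated), via aldol adduct 16 (not isolated)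
Conditions: Cs2CO3 (2 equiv), MeCN, rt to 60 °C, slow addition of 14; then aq. NH4Cl
Reagents that add atoms: none
Why: Cs2CO3 deprotonates 9 at the carbon between its two carbonyls (the future ring A position 6), which adds in a conjugate sense to the unsubstituted alkyne terminus of 14 (the future position 5) to give the vinylogous dicarbonyl 15, whose enone geometry equilibrates through the extended enolate. The closest known reaction type is the carbonate-mediated Michael–aldol (formal 3+3, Robinson-type) benzannulation of β-keto esters with ynones to salicylates. Ring A closes by a 6-(enolendo)-exo-trig intramolecular aldol addition of the aryloxy-bearing carbon (position 2) to the side-chain ketone (position 3) to give 16, and base-induced loss of water followed by keto–enol tautomerisation makes the closure irreversible through aromatisation. No stereocentre survives in 17, so none has to be controlled. The selectivity needed is in the aldol partner: the aryloxy-bearing methylene must attack the former ynone ketone, rather than the ketone-side methylene of the former ynone attacking the keto ester carbonyl. This is secured because the keto ester carbonyl is held as a non-electrophilic delocalised enolate, while the hydrogens of the aryloxy-bearing methylene are acidified by that carbonyl and by the aryloxy group, and only this pathway leads to an aromatic ring.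

Step 10
Reactants: 17 methyl 3-{3-[2-(4-benzyloxy-3-bromophenyl)ethyl]phenoxy}-2-hydroxy-4-{2-[4-(methoxymethoxy)phenyl]ethyl}benzoate
Product: 18 methyl 3-{3-[2-(4-benzyloxy-3-bromophenyl)ethyl]phenoxy}-2-methoxy-4-{2-[4-(methoxymethoxy)phenyl]ethyl}benzoate
Conditions: MeI, K2CO3, DMF, 50 °C
Reagents that add atoms: iodomethane, CI
Why: Williamson O-methylation of the chelated salicylate phenol should go to completion in a dipolar solvent, since it is the only acidic O–H in the molecule.

Step 11
Reactants: 18 methyl 3-{3-[2-(4-benzyloxy-3-bromophenyl)ethyl]phenoxy}-2-methoxy-4-{2-[4-(methoxymethoxy)phenyl]ethyl}benzoate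
Product: 19 3-{3-[2-(4-benzyloxy-3-bromophenyl)ethyl]phenoxy}-2-methoxy-4-{2-[4-(methoxymethoxy)phenyl]ethyl}benzoic acid
Conditions: LiOH·H2O, THF/MeOH/H2O, 60 °C; then dilute HCl, 0 °C
Reagents that add atoms: lithium hydroxide, [Li+].[OH-]
Why: Saponification of a methyl benzoate with one free ortho position should be unproblematic, and the aryl ethers, the MOM acetal and the bromide are stable to hydroxide.

Step 12
Reactants: 19 3-{3-[2-(4-benzyloxy-3-bromophenyl)ethyl]phenoxy}-2-methoxy-4-{2-[4-(methoxymethoxy)phenyl]ethyl}benzoic acid
Product: 20 2-{3-[2-(4-benzyloxy-3-bromophenyl)ethyl]phenoxy}-1-methoxy-3-{2-[4-(methoxymethoxy)phenyl]ethyl}benzene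
Conditions: Ag2CO3 (10 mol%), AcOH (5 mol%), DMSO, 120 °C
Reagents that add atoms: none
Why: Silver-catalysed protodecarboxylation is favoured by the ortho methoxy group, which accelerates loss of CO2 from the silver carboxylate before protonation of the carbon–silver bond, and monovalent silver should not insert into the aryl bromide.

Step 13
Reactants: 20 2-{3-[2-(4-benzyloxy-3-bromophenyl)ethyl]phenoxy}-1-methoxy-3-{2-[4-(methoxymethoxy)phenyl]ethyl}benzene
Product: 21 4-[2-(2-{3-[2-(4-benzyloxy-3-bromophenyl)ethyl]phenoxy}-3-methoxyphenyl)ethyl]phenol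
Conditions: conc. HCl (cat.), MeOH/THF, 50 °C
Reagents that add atoms: none
Why: Acid-catalysed acetal methanolysis should cleave the MOM group through its oxocarbenium ion while the benzyl, methyl and diaryl ethers remain intact.

Step 14
Reactants: 21 4-[2-(2-{3-[2-(4-benzyloxy-3-bromophenyl)ethyl]phenoxy}-3-methoxyphenyl)ethyl]phenol
Product: 22 O-benzyl ether of the target macrocycle (18-membered bis(bibenzyl) with benzyloxy on ring C)
Conditions: CuI (0.5 equiv), N,N-dimethylglycine hydrochloride, Cs2CO3, 1,4-dioxane (2 mM, slow addition of 21), 100 °C, Ar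
Reagents that add atoms: none
Why: Intramolecular Ullmann diaryl ether synthesis between the unhindered para-alkylphenoxide of ring D and the ring C bromide should close the 18-membered ring, with high dilution favouring cyclisation over oligomerisation and the two flexible ethano bridges keeping the ring free of strain.

Step 15
Reactants: 22 O-benzyl ether of the target macrocycle
Product: 23 CNP0309263.0 (target)
Conditions: H2 (1 atm), Pd/C, EtOAc/EtOH, rt
Reagents that add atoms: none
Why: Hydrogenolysis of the benzyl aryl ether over palladium should be clean at this stage because no bromide or alkene remains and the diaryl and methyl ethers are inert.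

**Compound list**

1 | 3-hydroxybenzyl alcohol | OCc1cccc(O)c1 | starting material
2 | (3-hydroxybenzyl)triphenylphosphonium bromide | [Br-].Oc1cccc(C[P+](c2ccccc2)(c2ccccc2)c2ccccc2)c1 | intermediate
3 | 3-bromo-4-hydroxybenzaldehyde | O=Cc1ccc(O)c(Br)c1 | starting material
4 | 4-(benzyloxy)-3-bromobenzaldehyde | O=Cc1ccc(OCc2ccccc2)c(Br)c1 | intermediate
5 | phosphonium ylide, potassium phenoxide form (not isolated) | [K+].[O-]c1cccc(C=P(c2ccccc2)(c2ccccc2)c2ccccc2)c1 | intermediate
6 | 3-[2-(4-benzyloxy-3-bromophenyl)ethenyl]phenol, E/Z mixture | Oc1cccc(C=Cc2ccc(OCc3ccccc3)c(Br)c2)c1 | intermediate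
7 | 3-[2-(4-benzyloxy-3-bromophenyl)ethyl]phenol | Oc1cccc(CCc2ccc(OCc3ccccc3)c(Br)c2)c1 | intermediate
8 | methyl 4-chloroacetoacetate | COC(=O)CC(=O)CCl | starting material
9 | methyl 4-{3-[2-(4-benzyloxy-3-bromophenyl)ethyl]phenoxy}-3-oxobutanoate | COC(=O)CC(=O)COc1cccc(CCc2ccc(OCc3ccccc3)c(Br)c2)c1 | intermediate
10 | methyl 3-(4-hydroxyphenyl)propanoate | COC(=O)CCc1ccc(O)cc1 | starting material
11 | methyl 3-[4-(methoxymethoxy)phenyl]propanoate | COC(=O)CCc1ccc(OCOC)cc1 | intermediate
12 | N-methoxy-N-methyl-3-[4-(methoxymethoxy)phenyl]propanamide | CON(C)C(=O)CCc1ccc(OCOC)cc1 | intermediate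
13 | bromomagnesium chelate of the tetrahedral adduct (not isolated) | CON(C)C(O[Mg]Br)(C#C)CCc1ccc(OCOC)cc1 | intermediate
14 | 5-[4-(methoxymethoxy)phenyl]pent-1-yn-3-one | C#CC(=O)CCc1ccc(OCOC)cc1 | intermediate
15 | Michael adduct, methyl 2-(aryloxyacetyl)-7-[4-(methoxymethoxy)phenyl]-5-oxohept-3-enoate, E/Z and racemic (not isolated) | COC(=O)C(C=CC(=O)CCc1ccc(OCOC)cc1)C(=O)COc1cccc(CCc2ccc(OCc3ccccc3)c(Br)c2)c1 | intermediate
16 | aldol adduct, methyl 3-aryloxy-4-hydroxy-4-{2-[4-(methoxymethoxy)phenyl]ethyl}-2-oxocyclohex-5-ene-1-carboxylate, diastereomer mixture (not isolated) | COC(=O)C1C=CC(O)(CCc2ccc(OCOC)cc2)C(Oc2cccc(CCc3ccc(OCc4ccccc4)c(Br)c3)c2)C1=O | intermediate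
17 | methyl 3-{3-[2-(4-benzyloxy-3-bromophenyl)ethyl]phenoxy}-2-hydroxy-4-{2-[4-(methoxymethoxy)phenyl]ethyl}benzoate | COC(=O)c1ccc(CCc2ccc(OCOC)cc2)c(Oc2cccc(CCc3ccc(OCc4ccccc4)c(Br)c3)c2)c1O | intermediate
18 | methyl 3-{3-[2-(4-benzyloxy-3-bromophenyl)ethyl]phenoxy}-2-methoxy-4-{2-[4-(methoxymethoxy)phenyl]ethyl}benzoate | COC(=O)c1ccc(CCc2ccc(OCOC)cc2)c(Oc2cccc(CCc3ccc(OCc4ccccc4)c(Br)c3)c2)c1OC | intermediate
19 | 3-{3-[2-(4-benzyloxy-3-bromophenyl)ethyl]phenoxy}-2-methoxy-4-{2-[4-(methoxymethoxy)phenyl]ethyl}benzoic acid | OC(=O)c1ccc(CCc2ccc(OCOC)cc2)c(Oc2cccc(CCc3ccc(OCc4ccccc4)c(Br)c3)c2)c1OC | intermediate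
20 | 2-{3-[2-(4-benzyloxy-3-bromophenyl)ethyl]phenoxy}-1-methoxy-3-{2-[4-(methoxymethoxy)phenyl]ethyl}benzene | COc1cccc(CCc2ccc(OCOC)cc2)c1Oc1cccc(CCc2ccc(OCc3ccccc3)c(Br)c2)c1 | intermediate
21 | 4-[2-(2-{3-[2-(4-benzyloxy-3-bromophenyl)ethyl]phenoxy}-3-methoxyphenyl)ethyl]phenol | COc1cccc(CCc2ccc(O)cc2)c1Oc1cccc(CCc2ccc(OCc3ccccc3)c(Br)c2)c1 | intermediate
22 | O-benzyl ether of the target macrocycle | COc1cccc2c1Oc1cccc(c1)CCc1ccc(OCc3ccccc3)c(c1)Oc1ccc(cc1)CC2 | intermediate
23 | CNP0309263.0 | COc1cccc2c1Oc1cccc(c1)CCc1ccc(O)c(c1)Oc1ccc(cc1)CC2 | target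

**Totals**

Total step count: 15. Longest linear sequence: 11 steps (steps 1, 3, 4, 5, 9, 10, 11, 12, 13, 14, 15).

**Steps most likely to fail**

1. Step 9. The aldol closure may proceed through the wrong enolisable position (the ketone-side methylene of the former ynone attacking the keto ester carbonyl). The Michael adduct may also lactonise through its dienol oxygen onto the ester, or the terminal ynone may oligomerise under base before the Michael addition. The fallback inverts the order of the two bond formations and sets out from 14 and 9. Alkynone 14 would be converted by double conjugate addition of methanol (cat. NaOMe, MeOH, rt) into the β-keto acetal 1,1-dimethoxy-5-[4-(methoxymethoxy)phenyl]pentan-3-one F1. The dianion of keto ester 9 (LDA, 2.2 equiv, THF, −78 °C; no alkyllithium, so that the aryl bromide is spared) would add through its aryloxy-bearing carbon to the ketone of F1. This forms the bond between ring A positions 2 and 3 first and without ambiguity, giving methyl 4-{3-[2-(4-benzyloxy-3-bromophenyl)ethyl]phenoxy}-5-(2,2-dimethoxyethyl)-5-hydroxy-7-[4-(methoxymethoxy)phenyl]-3-oxoheptanoate F2. Mild unmasking of the aldehyde (pyridinium p-toluenesulfonate, wet acetone, rt, which should spare the MOM ether) followed by piperidinium acetate in toluene would close the bond between positions 5 and 6 by intramolecular Knoevenagel condensation. Dehydration then aromatises the ring, and the route is rejoined at salicylate 17.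

2. Step 14. Intermolecular etherification to oligomers may outrun closure of the 18-membered ring, and the hindered position ortho to the benzyloxy group may undergo hydrodebromination instead of coupling. The fallback replaces the copper-catalysed halide coupling by an oxidative boron-based coupling and sets out from 21. Palladium-catalysed borylation (Pd(OAc)2, XPhos, tetrahydroxydiboron, KOAc, EtOH, 80 °C), in which zerovalent palladium inserts into the C–Br bond, would give the boronic acid [2-(benzyloxy)-5-(2-{3-[2-(2-(4-hydroxyphenyl)ethyl)-6-methoxyphenoxy]phenyl}ethyl)phenyl]boronic acid F3. An intramolecular Chan–Evans–Lam etherification with divalent copper (Cu(OAc)2, pyridine, 4 Å molecular sieves, CH2Cl2, air, high dilution, rt) would then form the same ring D oxygen to ring C bond and return to macrocycle 22.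

3. Step 5. Self-condensation of the chloro keto ester enolate and C-alkylation may compete with the desired O-alkylation and leave phenol 7 unconsumed. The fallback builds the keto ester by acylation instead of alkylation and sets out from 7. O-Alkylation with bromoacetic acid (NaH, THF/DMF, then acidification) would give {3-[2-(4-benzyloxy-3-bromophenyl)ethyl]phenoxy}acetic acid F4. Activation with 1,1'-carbonyldiimidazole in THF would give the acyl imidazole 1-({3-[2-(4-benzyloxy-3-bromophenyl)ethyl]phenoxy}acetyl)imidazole F5. Treatment in the same flask with potassium methyl malonate, MgCl2 and Et3N (magnesium malonate C-acylation with decarboxylation on acidic work-up) would return to keto ester 9.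

**Further compounds**

F1 | step 9 | 1,1-dimethoxy-5-[4-(methoxymethoxy)phenyl]pentan-3-one | COCOc1ccc(CCC(=O)CC(OC)OC)cc1
F2 | step 9 | methyl 4-{3-[2-(4-benzyloxy-3-bromophenyl)ethyl]phenoxy}-5-(2,2-dimethoxyethyl)-5-hydroxy-7-[4-(methoxymethoxy)phenyl]-3-oxoheptanoate (diastereomer mixture) | COC(=O)CC(=O)C(Oc1cccc(CCc2ccc(OCc3ccccc3)c(Br)c2)c1)C(O)(CC(OC)OC)CCc1ccc(OCOC)cc1
F3 | step 14 | [2-(benzyloxy)-5-(2-{3-[2-(2-(4-hydroxyphenyl)ethyl)-6-methoxyphenoxy]phenyl}ethyl)phenyl]boronic acid | COc1cccc(CCc2ccc(O)cc2)c1Oc1cccc(CCc2ccc(OCc3ccccc3)c(B(O)O)c2)c1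
F4 | step 5 | {3-[2-(4-benzyloxy-3-bromophenyl)ethyl]phenoxy}acetic acid | OC(=O)COc1cccc(CCc2ccc(OCc3ccccc3)c(Br)c2)c1
F5 | step 5 | 1-({3-[2-(4-benzyloxy-3-bromophenyl)ethyl]phenoxy}acetyl)imidazole | O=C(COc1cccc(CCc2ccc(OCc3ccccc3)c(Br)c2)c1)n1ccnc1
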